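Assumption: the name Altisin is taken to mean the structure in the SMILES, 5-hydroxy-7,8,2',6'-tetramethoxyflavone (C19H18O7). It has no stereocentre, so no configuration has to be set.

Flavone numbering is used throughout. Ring C is O1, C2, C3, C4, C4a, C8a. Ring A is C4a, C5, C6, C7, C8, C8a. Ring B is C1' to C6'.

## Analysis of the target

Altisin (7) is a flavone. Benzo ring A is fused along C4a–C8a to the 4-pyranone ring C, which carries the 2,6-dimethoxyphenyl ring B at C2. There is no stereocentre, and because ring B is symmetric the twisted C2–C1' axis creates no isomers, so the whole problem is regiochemical. Ring A is pentasubstituted (C4 at C4a, free OH at C5, OMe at C7 and C8, O1 at C8a, H only at C6), and its four oxygens sit in a 1,2,3,5 array in three different roles. The 5-OH must end up free beside four methyl ethers. Ring B is as nucleophilic at C3'/C5' as a resorcinol diether, which rules out late electrophilic substitution on ring A. Hot strong acid opens ring C at O1–C2 and closes it again through the oxygen on C5 (Wessely–Moser rearrangement), which turns the 5,7,8 pattern into the 5,6,7 pattern. The feature used here is that C5–OH and C8–OMe are para, so ring A is a hydroquinone monomethyl ether. In its two-electron-oxidized form (C5=O, ketal at C8), C8a is the β-carbon of both C5=O and C4=O. O1–C8a can therefore be made at a C–H bond by conjugate addition, and rearomatization returns exactly the 5-OH/8-OMe pair.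

## Retrosynthetic reasoning

**Cut O1–C8a (7 to 6 to 5 to 4).** Ring C has two C–O bonds.
- Cutting O1–C2, the usual choice, leaves a ring A that already needs all four oxygens and offers two ortho oxygens for closure.
- Cutting O1–C8a removes one oxygen from ring A, leaves C8a–H, and hands O1 to the side chain as the enol oxygen of β-diketone 4.
- C8a must then be electrophilic. This is achieved by oxidizing the para-methoxyphenol of 4 to quinone monoketal 5.
- The forward step has three tasks: oxidize the phenol selectively, add the enol oxygen to C8a (giving 6), and expel one ketal methoxy group so that ring A rearomatizes to 7.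
- The gains are threefold. Ring A of 4 is a simple 2-hydroxy-4,5-dimethoxyphenyl ketone. C4a has only one free ring neighbour, so the isomeric oxygenation pattern cannot form. The 5-OH is never protected and no methyl ether is ever cleaved.

**Cut C2–C3 (4 to 3).** The diketone is opened at the bond between the methylene carbon and the aroyl carbonyl, which in the forward sense is an intramolecular O-to-C acyl shift. Cutting C3–C4 instead would need an activated ring A acid with its phenol protected. In the chosen cut the phenol oxygen carries the aroyl group for a time and then returns as the future 5-OH, while the aroyl carbonyl oxygen becomes O1.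

**Cut the ester C–O bond (3 to 1 + 2).** Both fragments are catalogue compounds. Together they already contain all nineteen carbons and all seven oxygens of 7, so the route only has to reconnect them and remove two hydrogens.

## Alternatives that were turned down

Alternative 1: the textbook disconnection at O1–C2.
- Forward key step: an o-hydroxyacetophenone that already bears all four ring A oxygens is aroylated, rearranged (Baker–Venkataraman) and cyclodehydrated with acid to 2-(2,6-dimethoxyphenyl)-5,7,8-trimethoxy-4H-chromen-4-one A1. A chelating Lewis acid then cleaves the 5-OMe.
- Reason turned down: the ring A ketone must itself be made by a regioselective acylation and partial demethylation of a tetraoxygenated benzene. A methyl group is installed only to be removed. The last step must single out one of five methyl ethers. The acidic steps work on a skeleton that can isomerize by ring C opening once the 5-OH is free. It needs about twice the steps and makes no use of the para relation in ring A.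

Alternative 2: cut O1–C8a and C4–C4a together.
- Forward key step: 3,4,6-trimethoxybenzyne A2 takes up 3-(2,6-dimethoxyphenyl)propiolic acid A3. The carboxylate oxygen adds, the acyl group shifts to the aryl anion, and the phenoxide closes 6-endo-dig onto the ynone to give A1.
- Reason turned down: the triple bond C4a≡C8a is flanked by oxygen on both sides (C5–O and C8–O). Their inductive effects oppose each other, and the remote C7 methoxy group slightly favours an anion at C8a, which means oxygen attack at C4a. That leads to the isomer 2-(2,6-dimethoxyphenyl)-5,6,8-trimethoxy-4H-chromen-4-one A4. The aryne precursor and A3 each cost several steps, and the 5-demethylation is still needed.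

Alternative 3: cut C4a–C5 and C8–C8a, so that ring A is built by benzannulation.
- Forward key step: 2-(2,6-dimethoxyphenyl)-4H-pyran-4-one A5 is metalated at C6 and added to the more ketone-like carbonyl of 3-methoxycyclobut-3-ene-1,2-dione A6, and the alkoxide is methylated to cyclobutenone A7. Heating would open the four-membered ring (4π), close the dienylketene onto C4a (6π) and tautomerize to 7. The ketene carbon becomes C5–OH and the ether carbon becomes C8–OMe.
- Reason turned down: the step needs a carbanion on the β-carbon of a γ-pyranone that carries its own electrophilic carbonyl and is prone to ring opening, so the main risk sits before the key step. A5 and A6 each take about two steps, giving six or seven in all. A ring that can be bought with four of its five substituents would be built from scratch.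

Key step: step 3

## Route

Step 1
Reactants: 1 1-(2-hydroxy-4,5-dimethoxyphenyl)ethan-1-one; 2 2,6-dimethoxybenzoyl chloride
Product: 3 2-acetyl-4,5-dimethoxyphenyl 2,6-dimethoxybenzoate
Conditions: Et3N, DMAP (cat.), CH2Cl2, 0 °C to rt
Reagents that add atoms: none
Why: Acylation of a phenol by an acid chloride under nucleophilic catalysis; the acylpyridinium salt formed with DMAP should overcome both the shielding of the carbonyl group by its two ortho methoxy groups and the hydrogen bond that holds the phenol of 1, while the methyl ketone and the aryl ethers are inert.

Step 2
Reactants: 3 2-acetyl-4,5-dimethoxyphenyl 2,6-dimethoxybenzoate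
Product: 4 1-(2,6-dimethoxyphenyl)-3-(2-hydroxy-4,5-dimethoxyphenyl)propane-1,3-dione
Conditions: KOtBu (2.2 equiv), THF, 0 °C to rt; AcOH quench
Reagents that add atoms: none
Why: Baker–Venkataraman rearrangement, in which the potassium enolate of the acetyl group attacks the ester carbonyl through a six-membered transition state and the phenoxide leaves, an intramolecular Claisen condensation that forms C2–C3; the second equivalent of base holds 4 as its dianion and drives the equilibrium, and the mild quench avoids cyclodehydration through the phenol.

Step 3
Reactants: 4 1-(2,6-dimethoxyphenyl)-3-(2-hydroxy-4,5-dimethoxyphenyl)propane-1,3-dione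
Product: 7 Altisin (2-(2,6-dimethoxyphenyl)-5-hydroxy-7,8-dimethoxy-4H-chromen-4-one), via quinone monoketal 5 (not isolated), via oxa-Michael adduct 6 (not isolated)
Conditions: PhI(OAc)2 (1.0 equiv, slow addition), dry MeOH–CH2Cl2, 0 °C; evaporate (toluene chase); Et3N (20 mol %), CH2Cl2 (dilute), rt; then camphorsulfonic acid (40 mol %), rt
Reagents that add atoms: methanol, CO (supplies the second methoxy group at C8 of 5; one of the two equivalent ketal methoxy groups leaves again on aromatization)
Why: Proposed new method: PhI(OAc)2 binds the phenol oxygen of 4 at trivalent iodine and methanol attacks the para carbon C8, whose own methoxy group carries the developing charge best, so that iodobenzene leaves and quinone monoketal 5 forms, the standard oxidation of 4-methoxyphenols. In 5 the carbon C8a is the β-carbon of both the ring carbonyl C5=O and the side-chain carbonyl C4=O and bears only hydrogen, whereas C7 is deactivated as a vinylogous ester and C6 is an α-carbon, so C8a is the one acceptor site. The enolate oxygen on C2, set free by catalytic Et3N, adds to C8a in a favoured 6-endo-trig oxa-Michael closure (the same bond can form by oxa-6π electrocyclization of the C4-enol tautomer), which makes O1–C8a, closes ring C and gives 6; carbon C3 cannot compete because it would close a four-membered ring. Acid then ionizes one of the two ketal methoxy groups of 6, loss of H-8a aromatizes ring A irreversibly, and the C5 carbonyl returns as the free chelated 5-OH while the remaining methoxy group is the 8-OMe. The closest known reaction types are the conjugate addition of oxygen, sulfur, nitrogen and carbon nucleophiles to quinone monoketals followed by acid-induced loss of methanol, and the oxidative closure of 2-hydroxybenzophenones to xanthones through quinonoid intermediates; new is a β-diketone enol oxygen as the nucleophile and a 4-pyranone as the ring formed. Chemoselectivity rests on the substrate: ring A is the only ring with a free phenol, neutral PhI(OAc)2 attacks β-diketones only slowly without added acid or base, and ring B has no hydroxyl group. Regioselectivity is structural, since the acyl-bearing C4a has C8a as its only free ring neighbour and the 5,6,7 isomer cannot arise; removal of methanol before the base is added takes away the competing external nucleophile, and the oxidant is spent before 7 appears. The stereocentre C8a of 6 is racemic and is erased on aromatization.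

## Compound list

1 | 1-(2-hydroxy-4,5-dimethoxyphenyl)ethan-1-one | CC(=O)c1cc(OC)c(OC)cc1O | starting material
2 | 2,6-dimethoxybenzoyl chloride | COc1cccc(OC)c1C(=O)Cl | starting material
3 | 2-acetyl-4,5-dimethoxyphenyl 2,6-dimethoxybenzoate | CC(=O)c1cc(OC)c(OC)cc1OC(=O)c1c(OC)cccc1OC | intermediate
4 | 1-(2,6-dimethoxyphenyl)-3-(2-hydroxy-4,5-dimethoxyphenyl)propane-1,3-dione | COc1cccc(OC)c1C(=O)CC(=O)c1cc(OC)c(OC)cc1O | intermediate
5 | 1-(2,6-dimethoxyphenyl)-3-(3,3,4-trimethoxy-6-oxocyclohexa-1,4-dien-1-yl)propane-1,3-dione (quinone monoketal, not isolated) | COc1cccc(OC)c1C(=O)CC(=O)C1=CC(OC)(OC)C(OC)=CC1=O | intermediate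
6 | 2-(2,6-dimethoxyphenyl)-5-hydroxy-7,8,8-trimethoxy-8,8a-dihydro-4H-chromen-4-one (enol form, racemic at C8a, not isolated) | COC1=CC(O)=C2C(=O)C=C(c3c(OC)cccc3OC)OC2C1(OC)OC | intermediate
7 | Altisin, 2-(2,6-dimethoxyphenyl)-5-hydroxy-7,8-dimethoxy-4H-chromen-4-one | COc1cccc(OC)c1-c1cc(=O)c2c(O)cc(OC)c(OC)c2o1 | target

## Step count and risks

Total step count: 3. Longest linear sequence: 3.

**Step 3 (key step, proposed new method).** Four processes could divert it.
- The oxidant could attack the enolized carbon C3 instead of dearomatizing the phenol, because the phenol is chelated to C4=O and so exchanges more slowly at iodine.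
- Residual methanol could add to C8a ahead of the enol oxygen and then aromatize under acid.
- The new para-methoxyphenol could be oxidized further if ring closure begins while oxidant is still present.
- Traces of water could hydrolyse the ketal, with loss of the 8-methyl group.

The fallback uses known chemistry only, sets out from 2 and returns at 7. 1-(2-Hydroxy-3,4,6-trimethoxyphenyl)ethan-1-one F1 would be acylated with 2 (pyridine, DMAP) to 2-acetyl-3,5,6-trimethoxyphenyl 2,6-dimethoxybenzoate F2. KOtBu would rearrange this to 1-(2,6-dimethoxyphenyl)-3-(2-hydroxy-3,4,6-trimethoxyphenyl)propane-1,3-dione F3. H2SO4 in AcOH would cyclodehydrate F3 to 2-(2,6-dimethoxyphenyl)-5,7,8-trimethoxy-4H-chromen-4-one F4, which is the same compound as A1. BCl3 in CH2Cl2 at low temperature would then cleave only the methoxy group chelated to C4=O and give 7.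

**Step 2.** The enolate must attack a carbonyl group flanked by two ortho methoxy groups. The acyl shift may therefore be slow, and cleavage of the ester by adventitious hydroxide may take over and return the phenol. The fallback sets out from 1 and returns at 4, and it forms the same C2–C3 bond on an unhindered aldehyde. The dianion of 1 (LiN(SiMe3)2, 2.2 equiv, THF, −78 °C) would add to 2,6-dimethoxybenzaldehyde F5 to give racemic 3-(2,6-dimethoxyphenyl)-3-hydroxy-1-(2-hydroxy-4,5-dimethoxyphenyl)propan-1-one F6. MnO2 in CH2Cl2 would oxidize its benzylic alcohol to 4.

**Step 1.** O-acylation may stall, because the phenol is hydrogen-bonded to the acetyl group and the acid chloride is shielded, and moisture may then consume the acid chloride. The fallback sets out from 1 and 2 and returns at 4, skipping the ester altogether. The lithium dianion of 1 (LiN(SiMe3)2, 3 equiv, THF, −78 °C) would be C-acylated directly by 2, an intermolecular Claisen-type acylation of an o-hydroxyacetophenone polyanion.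

## Further compounds

F1 | step 3 | 1-(2-hydroxy-3,4,6-trimethoxyphenyl)ethan-1-one | CC(=O)c1c(O)c(OC)c(OC)cc1OC
F2 | step 3 | 2-acetyl-3,5,6-trimethoxyphenyl 2,6-dimethoxybenzoate | CC(=O)c1c(OC)cc(OC)c(OC)c1OC(=O)c1c(OC)cccc1OC
F3 | step 3 | 1-(2,6-dimethoxyphenyl)-3-(2-hydroxy-3,4,6-trimethoxyphenyl)propane-1,3-dione | COc1cccc(OC)c1C(=O)CC(=O)c1c(O)c(OC)c(OC)cc1OC
F4 | step 3 | 2-(2,6-dimethoxyphenyl)-5,7,8-trimethoxy-4H-chromen-4-one | COc1cccc(OC)c1-c1cc(=O)c2c(OC)cc(OC)c(OC)c2o1
F5 | step 2 | 2,6-dimethoxybenzaldehyde | COc1cccc(OC)c1C=O
F6 | step 2 | 3-(2,6-dimethoxyphenyl)-3-hydroxy-1-(2-hydroxy-4,5-dimethoxyphenyl)propan-1-one (racemic) | COc1cccc(OC)c1C(O)CC(=O)c1cc(OC)c(OC)cc1O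
F0 | step 1 | none | none
A1 | alternative 1 | 2-(2,6-dimethoxyphenyl)-5,7,8-trimethoxy-4H-chromen-4-one | COc1cccc(OC)c1-c1cc(=O)c2c(OC)cc(OC)c(OC)c2o1
A2 | alternative 2 | 3,4,6-trimethoxybenzyne (1,2-didehydro-3,4,6-trimethoxybenzene) | COC1=CC(OC)=C(OC)C#C1
A3 | alternative 2 | 3-(2,6-dimethoxyphenyl)propiolic acid | COc1cccc(OC)c1C#CC(=O)O
A4 | alternative 2 | 2-(2,6-dimethoxyphenyl)-5,6,8-trimethoxy-4H-chromen-4-one | COc1cccc(OC)c1-c1cc(=O)c2c(OC)c(OC)cc(OC)c2o1
A5 | alternative 3 | 2-(2,6-dimethoxyphenyl)-4H-pyran-4-one | COc1cccc(OC)c1-c1cc(=O)cco1
A6 | alternative 3 | 3-methoxycyclobut-3-ene-1,2-dione | COC1=CC(=O)C1=O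
A7 | alternative 3 | 2-(2,6-dimethoxyphenyl)-6-(1,2-dimethoxy-4-oxocyclobut-2-en-1-yl)-4H-pyran-4-one (racemic) | COC1=CC(=O)C1(OC)c1cc(=O)cc(-c2c(OC)cccc2OC)o1
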